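**Retrosynthetic overview** (chain numbered C1 = CH2OAc to C15 = ring CMe2)
1. The route rests on C11, the tetrasubstituted ether carbon of the oxane ring (bonded to ring O, CH3, C10 and C12). It is traced back to the all-carbon α-quaternary carbon of (R)-2-allyl-2-methylcyclopentanone 4, whose carbonyl carbon is C15.
2. C11–O bond and oxan-2-one 5 ⇐ Baeyer–Villiger ring expansion of 4. The five-membered carbocycle is closed first (Dieckmann), then expanded into the only ring of the target; no other ring is formed.
3. C15 gem-dimethyl ⇐ lactone carbonyl (MeLi, then AlMe3 on the methyl ketal); C8–C10 ⇐ the allyl group (hydroboration, bromide 10).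
4. C7 ⇐ Cu-catalysed asymmetric conjugate addition of the Grignard reagent of 10 to crotonate thioester 11; C4 ⇐ Wittig methylenation.
5. C3–C4 ⇐ B-alkyl Suzuki coupling of alkene 15 with bromoalkene 22 (C1–C3; C2 is C5 of L-ascorbic acid), then acetonide → diacetate.

Key step: step 3

Assumption: the hand of each chiral ligand (steps 2 and 8) is assigned from the accepted models for these catalyst families; both antipodes are available, so a reversed sense would be corrected by the ligand alone. The oxane C2 (= C11) keeps one spatial arrangement from 4 to 26; its descriptor changes from R to S at 13 only through CIP priorities.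

**Route**

Step 1
Reactants: 1 diallyl adipate
Product: 3 allyl 1-methyl-2-oxocyclopentane-1-carboxylate (racemic), via sodium enolate 2 (not isolated)
Conditions: NaH (1.1 equiv), allyl alcohol (cat.), THF, 40 → 65 °C; then MeI (1.5 equiv), 40 °C
Reagents that add atoms: iodomethane, CI
Why: Dieckmann condensation gives the stabilised sodium enolate 2 of the five-membered β-keto ester, which is C-methylated in the same flask (SN2 on MeI); the quaternary centre is racemic here and is re-set in step 2.

Step 2
Reactants: 3 allyl 1-methyl-2-oxocyclopentane-1-carboxylate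
Product: 4 (R)-2-allyl-2-methylcyclopentanone
Conditions: Pd2(dba)3 (2.5 mol%), (R)-(p-CF3)3-t-BuPHOX (6 mol%), toluene, 25–30 °C; careful concentration (volatile)
Reagents that add atoms: none
Why: Decarboxylative asymmetric allylic alkylation (Tsuji allylation with a chiral phosphinooxazoline): oxidative addition and loss of CO2 give a Pd(allyl) enolate that is the same from either enantiomer of 3, and inner-sphere C–C bond formation within the (R)-PHOX complex sets the quaternary centre (future C11) as (R).

Step 3
Reactants: 4 (R)-2-allyl-2-methylcyclopentanone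
Product: 5 (R)-6-allyl-6-methyloxan-2-one
Conditions: Me3SiOOSiMe3 (1.5 equiv), TMSOTf (10 mol%), CH2Cl2, −78 → −40 °C; cold pyridine/NaHCO3 quench
Reagents that add atoms: bis(trimethylsilyl) peroxide, C[Si](C)(C)OO[Si](C)(C)C
Why: Baeyer–Villiger oxidation: TMSOTf activates the ketone, the silyl peroxide adds to give a silylated Criegee adduct, and the C–C bond antiperiplanar to the O–O bond migrates to oxygen with loss of hexamethyldisiloxane. The closest known reaction type is the Lewis-acid-promoted bis(trimethylsilyl) peroxide oxidation of α,α-disubstituted cycloalkanones to lactones in the presence of C=C bonds. The oxan-2-one ring is not closed by a cyclisation but arises by 1,2-shift ring expansion of the cyclopentanone (five- to six-membered, oxygen inserted between C11 and C15). The C11 stereocentre is carried over from 4: the concerted shift proceeds with retention at the migrating carbon, so the (R)-quaternary carbon becomes the (R)-tertiary C–O carbon. Two selectivities are needed: migration of the quaternary carbon and not the ring CH2, secured by the higher migratory aptitude of the more substituted carbon, and oxidation of C=O and not the allyl C=C, secured by a peroxide that reacts only after adding to the activated carbonyl and does not epoxidise an unactivated terminal alkene at low temperature.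

Step 4
Reactants: 5 (R)-6-allyl-6-methyloxan-2-one
Product: 7 (6R)-6-allyl-2-methoxy-2,6-dimethyloxane (C2 epimers), via lactol 6 (not isolated)
Conditions: MeLi (1.05 equiv), THF, −78 °C; AcOH quench, aqueous work-up; crude in MeOH, PPTS (cat.), 3 Å MS, rt
Reagents that add atoms: methyllithium, [Li]C; methanol, CO
Why: One equivalent of MeLi adds to the δ-lactone to give a tetrahedral lithium alkoxide that survives at −78 °C (first C15 methyl), and acid-catalysed ketalisation in methanol fixes the lactol as the cyclic methyl ketal; the C11–O bond is not involved, so C11 keeps its configuration.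

Step 5
Reactants: 7 (6R)-6-allyl-2-methoxy-2,6-dimethyloxane
Product: 8 (R)-2-allyl-2,6,6-trimethyloxane
Conditions: Me3Al (3 equiv), TMSOTf (0.2 equiv), CH2Cl2, −78 → −20 °C; Rochelle salt work-up
Reagents that add atoms: trimethylaluminium, C[Al](C)C
Why: Ketal C-methylation of the C-glycosidation type: Lewis-acid ionisation of the exocyclic C15–OMe bond gives a cyclic oxocarbenium ion that should take a methyl group from AlMe3 at low temperature faster than the allyl group can trap it, making C15 gem-dimethyl without ionising C11.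

Step 6
Reactants: 8 (R)-2-allyl-2,6,6-trimethyloxane
Product: 9 (R)-3-(2,6,6-trimethyloxan-2-yl)propan-1-ol
Conditions: 9-BBN (1.3 equiv), THF, 0 °C → rt; then 3 M NaOH, 30% H2O2, 0 °C → rt
Reagents that add atoms: hydrogen peroxide, OO
Why: Hydroboration–oxidation: the bulky 9-BBN places boron on the terminal alkene carbon (C8) and alkaline peroxide replaces boron by OH, the di-tertiary ether being inert.

Step 7
Reactants: 9 (R)-3-(2,6,6-trimethyloxan-2-yl)propan-1-ol
Product: 10 (R)-2-(3-bromopropyl)-2,6,6-trimethyloxane
Conditions: CBr4 (1.3 equiv), PPh3 (1.4 equiv), CH2Cl2, 0 °C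
Reagents that add atoms: carbon tetrabromide, BrC(Br)(Br)Br
Why: Appel reaction: the alkoxyphosphonium ion of the primary alcohol is displaced by bromide in an SN2 step under neutral conditions that leave the tertiary ether untouched.

Step 8
Reactants: 10 (R)-2-(3-bromopropyl)-2,6,6-trimethyloxane; 11 S-ethyl (E)-but-2-enethioate
Product: 13 S-ethyl (3S)-3-methyl-6-[(2S)-2,6,6-trimethyloxan-2-yl]hexanethioate, via Grignard reagent 12 (not isolated)
Conditions: Mg, Et2O, reflux; then CuBr·SMe2 (5 mol%), (R,S_Fe)-Josiphos (6 mol%), t-BuOMe, −75 °C, slow addition of 11 (1.0 equiv to 1.2 equiv of 12); 1 M HCl quench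
Reagents that add atoms: none
Why: Copper-catalysed asymmetric conjugate addition of a Grignard reagent to an α,β-unsaturated thioester: the chiral Cu–Josiphos complex transfers the alkyl group to the Re face of C3 of the (E)-enethioate, which sets C7 ((3S) in 13, (R) in the target by a change of CIP priorities only), while low temperature and slow addition suppress uncatalysed 1,2-addition.

Step 9
Reactants: 13 S-ethyl (3S)-3-methyl-6-[(2S)-2,6,6-trimethyloxan-2-yl]hexanethioate
Product: 14 (3S)-3-methyl-6-[(2S)-2,6,6-trimethyloxan-2-yl]hexanal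
Conditions: Et3SiH (3 equiv), 10% Pd/C (5 mol%), acetone, rt
Reagents that add atoms: none
Why: Fukuyama reduction: Pd inserts into the C–S bond and the acylpalladium is reduced by the silane to the aldehyde without over-reduction; C7 is β to the carbonyl and cannot epimerise.

Step 10
Reactants: 14 (3S)-3-methyl-6-[(2S)-2,6,6-trimethyloxan-2-yl]hexanal
Product: 15 (2S)-2,6,6-trimethyl-2-[(4S)-4-methylhept-6-en-1-yl]oxane
Conditions: Ph3PCH3Br (1.5 equiv), KHMDS (1.4 equiv), THF, 0 °C; then 14, 0 °C → rt
Reagents that add atoms: methyltriphenylphosphonium bromide, C[P+](c1ccccc1)(c1ccccc1)c1ccccc1.[Br-]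
Why: Wittig methylenation of the unhindered aldehyde adds C4 as a terminal alkene.

Step 11
Reactants: 16 L-ascorbic acid
Product: 17 L-gulono-1,4-lactone
Conditions: H2 (3–4 atm), 10% Pd/C, H2O, 50 °C
Reagents that add atoms: none
Why: Catalytic hydrogenation of the enediol occurs from the ring face opposite the C4 side chain to give the all-cis lactone, and the C5 stereocentre (future C2 of the target) is untouched.

Step 12
Reactants: 17 L-gulono-1,4-lactone
Product: 18 5,6-O-isopropylidene-L-gulono-1,4-lactone
Conditions: 2-methoxypropene (1.3 equiv), p-TsOH (cat.), DMF, 10 °C → rt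
Reagents that add atoms: 2-methoxypropene, COC(C)=C
Why: Acid-catalysed acetal exchange under kinetic control engages the primary C6–OH first and closes the terminal 5,6-dioxolane.

Step 13
Reactants: 18 5,6-O-isopropylidene-L-gulono-1,4-lactone
Product: 19 (S)-2,2-dimethyl-1,3-dioxolane-4-carbaldehyde
Conditions: NaIO4 (2.1 equiv), H2O, pH 5.5 (NaOH), 0 °C → rt; used fresh
Reagents that add atoms: none
Why: Malaprade glycol cleavage: periodate cleaves C2–C3, the resulting glyoxylate ester hydrolyses, and a second cleavage of the α-hydroxy aldehyde removes C3 as formic acid, leaving C4–C6 as the (S)-aldehyde whose stereocentre is the unchanged C5 of ascorbic acid.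

Step 14
Reactants: 19 (S)-2,2-dimethyl-1,3-dioxolane-4-carbaldehyde
Product: 20 (R)-2,2-dimethyl-4-vinyl-1,3-dioxolane
Conditions: Ph3PCH3Br (1.3 equiv), KHMDS (1.25 equiv), THF, 0 °C; then 19 at −78 → 0 °C; kept as a solution (volatile)
Reagents that add atoms: methyltriphenylphosphonium bromide, C[P+](c1ccccc1)(c1ccccc1)c1ccccc1.[Br-]
Why: Wittig methylenation with a preformed ylide at low temperature, conditions under which the α-alkoxy aldehyde should not enolise.

Step 15
Reactants: 20 (R)-2,2-dimethyl-4-vinyl-1,3-dioxolane
Product: 22 (S)-4-(1-bromovinyl)-2,2-dimethyl-1,3-dioxolane, via dibromide 21 (not isolated)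
Conditions: Br2 (1.05 equiv), K2CO3 (solid), CH2Cl2, −78 °C; solvent exchange; DBU (1.5 equiv), DMF, rt → 50 °C
Reagents that add atoms: bromine, BrBr
Why: Anti addition of bromine and then E2 dehydrobromination with DBU: the internal C–H is acidified by its own bromine and the adjacent C–O bond, so HBr is lost with the primary bromide to give the 2-bromo-1-alkene (known regiochemistry for vicinal dibromides next to an oxygen function), and the dioxolane stereocentre carries no acidic hydrogen.

Step 16
Reactants: 15 (2S)-2,6,6-trimethyl-2-[(4S)-4-methylhept-6-en-1-yl]oxane; 22 (S)-4-(1-bromovinyl)-2,2-dimethyl-1,3-dioxolane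
Product: 24 (4R)-2,2-dimethyl-4-{(6R)-6-methyl-9-[(2S)-2,6,6-trimethyloxan-2-yl]non-1-en-2-yl}-1,3-dioxolane, via B-alkyl-9-BBN 23 (not isolated)
Conditions: 9-BBN (1.3 equiv), THF, rt; then 3 M aq. Cs2CO3, 22 (1.2 equiv), PdCl2(dppf) (5 mol%), AsPh3 (5 mol%), DMF, rt
Reagents that add atoms: none
Why: B-alkyl Suzuki–Miyaura coupling: 9-BBN adds to the terminal carbon (C4) of 15, the base-activated borate transmetallates to the alkenylpalladium bromide formed from 22, and reductive elimination forms the C3–C4 bond with no stereocentre involved.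

Step 17
Reactants: 24 (4R)-2,2-dimethyl-4-{(6R)-6-methyl-9-[(2S)-2,6,6-trimethyloxan-2-yl]non-1-en-2-yl}-1,3-dioxolane
Product: 25 (2R,7R)-7-methyl-3-methylidene-10-[(2S)-2,6,6-trimethyloxan-2-yl]decane-1,2-diol
Conditions: AcOH/H2O/THF (3:1:1), 45 °C
Reagents that add atoms: none
Why: Acid-catalysed hydrolysis of the terminal acetonide under conditions too mild to ionise the di-tertiary oxane ether or the allylic C2–O bond.

Step 18
Reactants: 25 (2R,7R)-7-methyl-3-methylidene-10-[(2S)-2,6,6-trimethyloxan-2-yl]decane-1,2-diol
Product: 26 (2R,7R)-7-methyl-3-methylidene-10-[(2S)-2,6,6-trimethyloxan-2-yl]decane-1,2-diyl diacetate (CNP0136694.1)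
Conditions: Ac2O (3 equiv), pyridine, DMAP (cat.), CH2Cl2, 0 °C → rt
Reagents that add atoms: acetic anhydride, CC(=O)OC(C)=O
Why: DMAP-catalysed acylation of the primary and the secondary allylic alcohol with retention at C2.

**Compound list**
1 | diallyl adipate | C=CCOC(=O)CCCCC(=O)OCC=C | starting material
2 | sodium enolate of allyl 2-oxocyclopentane-1-carboxylate | C=CCOC(=O)C1=C([O-])CCC1.[Na+] | intermediate
3 | allyl 1-methyl-2-oxocyclopentane-1-carboxylate (racemic) | C=CCOC(=O)C1(C)CCCC1=O | intermediate
4 | (R)-2-allyl-2-methylcyclopentanone | C=CC[C@@]1(C)CCCC1=O | intermediate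
5 | (R)-6-allyl-6-methyloxan-2-one | C=CC[C@@]1(C)CCCC(=O)O1 | intermediate
6 | (6R)-6-allyl-2,6-dimethyloxan-2-ol (lactol, C2 epimers, in equilibrium with its open hydroxy ketone) | C=CC[C@@]1(C)CCCC(C)(O)O1 | intermediate
7 | (6R)-6-allyl-2-methoxy-2,6-dimethyloxane (C2 epimers) | C=CC[C@@]1(C)CCCC(C)(OC)O1 | intermediate
8 | (R)-2-allyl-2,6,6-trimethyloxane | C=CC[C@@]1(C)CCCC(C)(C)O1 | intermediate
9 | (R)-3-(2,6,6-trimethyloxan-2-yl)propan-1-ol | OCCC[C@@]1(C)CCCC(C)(C)O1 | intermediate
10 | (R)-2-(3-bromopropyl)-2,6,6-trimethyloxane | BrCCC[C@@]1(C)CCCC(C)(C)O1 | intermediate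
11 | S-ethyl (E)-but-2-enethioate | C/C=C/C(=O)SCC | starting material
12 | {3-[(R)-2,6,6-trimethyloxan-2-yl]propyl}magnesium bromide | Br[Mg]CCC[C@@]1(C)CCCC(C)(C)O1 | intermediate
13 | S-ethyl (3S)-3-methyl-6-[(2S)-2,6,6-trimethyloxan-2-yl]hexanethioate | CCSC(=O)C[C@@H](C)CCC[C@@]1(C)CCCC(C)(C)O1 | intermediate
14 | (3S)-3-methyl-6-[(2S)-2,6,6-trimethyloxan-2-yl]hexanal | O=CC[C@@H](C)CCC[C@@]1(C)CCCC(C)(C)O1 | intermediate
15 | (2S)-2,6,6-trimethyl-2-[(4S)-4-methylhept-6-en-1-yl]oxane | C=CC[C@@H](C)CCC[C@@]1(C)CCCC(C)(C)O1 | intermediate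
16 | L-ascorbic acid | C([C@@H]([C@@H]1C(=C(C(=O)O1)O)O)O)O | starting material
17 | L-gulono-1,4-lactone | C([C@@H]([C@@H]1[C@@H]([C@@H](C(=O)O1)O)O)O)O | intermediate
18 | 5,6-O-isopropylidene-L-gulono-1,4-lactone | C1[C@@H]([C@@H]2[C@@H]([C@@H](C(=O)O2)O)O)OC(C)(C)O1 | intermediate
19 | (S)-2,2-dimethyl-1,3-dioxolane-4-carbaldehyde | CC1(C)OC[C@@H](C=O)O1 | intermediate
20 | (R)-2,2-dimethyl-4-vinyl-1,3-dioxolane | CC1(C)OC[C@@H](C=C)O1 | intermediate
21 | (4S)-4-(1,2-dibromoethyl)-2,2-dimethyl-1,3-dioxolane (epimers at CHBr) | CC1(C)OC[C@@H](C(Br)CBr)O1 | intermediate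
22 | (S)-4-(1-bromovinyl)-2,2-dimethyl-1,3-dioxolane | CC1(C)OC[C@@H](C(Br)=C)O1 | intermediate
23 | 9-{(4R)-4-methyl-7-[(2S)-2,6,6-trimethyloxan-2-yl]heptyl}-9-borabicyclo[3.3.1]nonane | B1(C2CCCC1CCC2)CCC[C@@H](C)CCC[C@@]1(C)CCCC(C)(C)O1 | intermediate
24 | (4R)-2,2-dimethyl-4-{(6R)-6-methyl-9-[(2S)-2,6,6-trimethyloxan-2-yl]non-1-en-2-yl}-1,3-dioxolane | C=C(CCC[C@@H](C)CCC[C@@]1(C)CCCC(C)(C)O1)[C@@H]1COC(C)(C)O1 | intermediate
25 | (2R,7R)-7-methyl-3-methylidene-10-[(2S)-2,6,6-trimethyloxan-2-yl]decane-1,2-diol | C=C(CCC[C@@H](C)CCC[C@@]1(C)CCCC(C)(C)O1)[C@H](CO)O | intermediate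
26 | (2R,7R)-7-methyl-3-methylidene-10-[(2S)-2,6,6-trimethyloxan-2-yl]decane-1,2-diyl diacetate | C=C(CCC[C@@H](C)CCC[C@@]1(C)CCCC(C)(C)O1)[C@H](COC(C)=O)OC(C)=O | target

**Totals**
Total step count: 18. Longest linear sequence: 13 steps (steps 1–10, 16, 17, 18, from diallyl adipate).

**Steps most likely to fail**

1. Step 5 (ketal methylation). What may go wrong: the cyclic oxocarbenium ion is trapped intramolecularly by the allyl group (oxonia-Prins closure across the ring) or loses a proton to the exocyclic enol ether before methyl transfer. The fallback avoids any oxocarbenium ion and never breaks the C11–O bond. It sets out from lactol 6, worked up after the MeLi addition of step 4 and reacting through its open hydroxy ketone form. Wittig methylenation (Ph3P=CH2, THF) should give (R)-4,8-dimethylnona-1,8-dien-4-ol F3. Intramolecular alkoxymercuration with Hg(OCOCF3)2 in dry CH2Cl2 should add the tertiary C11–OH in the Markovnikov sense to the 1,1-disubstituted alkene (6-exo), giving {[(6R)-6-allyl-2,6-dimethyloxan-2-yl]methyl}mercury trifluoroacetate F4; the allyl alkene has no favourable ring size and no external nucleophile. Reductive demercuration (NaBH4, aq. NaOH) turns the CH2Hg group into the second C15 methyl, and the fallback comes back to the route at 8.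

2. Step 3 (key step). What may go wrong: oxidation of the allyl C=C in competition with the ketone, or Lewis-acid ionisation of the tertiary alkyl C–O bond of the lactone once formed. The fallback keeps the same ring expansion but masks the alkene so that a buffered peracid can be used. It sets out from 4: Br2 in CH2Cl2 at −78 °C should give (2R)-2-(2,3-dibromopropyl)-2-methylcyclopentan-1-one F1. Baeyer–Villiger oxidation with mCPBA/NaHCO3 in CH2Cl2 at rt should give (6R)-6-(2,3-dibromopropyl)-6-methyloxan-2-one F2, with the same retentive quaternary-carbon migration. Zinc dust in AcOH/Et2O regenerates the alkene, and the fallback comes back at 5.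

3. Step 8 (asymmetric conjugate addition). What may go wrong: poor facial selectivity at C7, or uncatalysed background addition, with a Grignard reagent that carries a coordinating ether oxygen. The fallback replaces catalyst control by auxiliary control. It sets out from 10, through Grignard reagent 12. The acceptor is (S)-3-[(E)-but-2-enoyl]-4-phenyloxazolidin-2-one F5, made from (S)-4-phenyloxazolidin-2-one, n-BuLi and crotonyl chloride. Addition of 12 with CuBr·SMe2 in THF at −40 °C should occur anti to the phenyl group of the Mg-chelated s-cis imide, giving (S)-3-{(3S)-3-methyl-6-[(2S)-2,6,6-trimethyloxan-2-yl]hexanoyl}-4-phenyloxazolidin-2-one F6; this diastereomer can be purified. Displacement with LiSEt (EtSH, n-BuLi, THF, 0 °C) releases the auxiliary, and the fallback comes back at thioester 13.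

**Further compounds**
F1 | step 3 | (2R)-2-(2,3-dibromopropyl)-2-methylcyclopentan-1-one (epimers at CHBr) | BrCC(Br)C[C@@]1(C)CCCC1=O
F2 | step 3 | (6R)-6-(2,3-dibromopropyl)-6-methyloxan-2-one (epimers at CHBr) | BrCC(Br)C[C@@]1(C)CCCC(=O)O1
F3 | step 5 | (R)-4,8-dimethylnona-1,8-dien-4-ol | C=CC[C@@](O)(C)CCCC(C)=C
F4 | step 5 | {[(6R)-6-allyl-2,6-dimethyloxan-2-yl]methyl}mercury trifluoroacetate (C2 epimers) | C=CC[C@@]1(C)CCCC(C)(C[Hg]OC(=O)C(F)(F)F)O1
F5 | step 8 | (S)-3-[(E)-but-2-enoyl]-4-phenyloxazolidin-2-one | C/C=C/C(=O)N1[C@@H](c2ccccc2)COC1=O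
F6 | step 8 | (S)-3-{(3S)-3-methyl-6-[(2S)-2,6,6-trimethyloxan-2-yl]hexanoyl}-4-phenyloxazolidin-2-one | O=C(C[C@@H](C)CCC[C@@]1(C)CCCC(C)(C)O1)N1[C@@H](c2ccccc2)COC1=O
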